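**Plan**
- Cuts: (a) the acyl C–O bond of the stearate. (b) In the oxepine ring, C3 is re-joined to C5. C4 then becomes a cyclopropane CH2, the exocyclic =CH2 becomes CH2OH, and the oxepine shrinks to a pyran (a cyclopropa[c]chromene carbinol). (c) That CH2 is removed (alkene + carbenoid). (d) The O1–C2 and C3–C4 bonds of the 2H-chromene are cut (salicylaldehyde + acrolein).
- Enabling feature: C5–C4–C3(=CH2) of the oxepine ring is a homoallyl array. C5 is benzylic and sits on C5a, ortho to the O1-bearing C9a, so a cation at C5 is an o-alkoxybenzyl cation. Its only β-hydrogens are on C4. The array is what a cyclopropylcarbinyl-to-homoallyl opening followed by proton loss delivers.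
- Forward order: benzene ring bought, then pyran ring (domino oxa-Michael/aldol), then fused cyclopropane (one carbon). A six-to-seven ring enlargement sets the oxepine, the exocyclic methylene and C4=C5 together; ester reduction and stearoylation follow.
- Stereochemistry: the target has no stereocentre and C4=C5 is cis by ring constraint. The two cyclopropane centres are transient, racemic and erased in the key step.

Key step: step 4

Remark: the target SMILES contains no stereocentre, so the molecule is achiral and no enantiomer has to be selected. Compounds 6 and 7 are carried as racemates, with one enantiomer drawn.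

**Step 1**
Reactants: 1 methyl 3-formyl-4-hydroxybenzoate; 2 acrolein
Product: 4 methyl 3-formyl-2H-chromene-6-carboxylate, via oxa-Michael adduct 3 (not isolated)
Conditions: K2CO3, 1,4-dioxane, reflux
Reagents that add atoms: none
Why: Domino oxa-Michael addition/intramolecular aldol condensation of a salicylaldehyde with acrolein, the standard entry to 2H-chromene-3-carbaldehydes; the ortho-formyl group captures the enolate of 3 and loss of water gives the conjugated enal without forming a stereocentre.

**Step 2**
Reactants: 4 methyl 3-formyl-2H-chromene-6-carboxylate
Product: 5 methyl 3-(hydroxymethyl)-2H-chromene-6-carboxylate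
Conditions: NaBH4, MeOH–THF, 0 °C
Reagents that add atoms: none
Why: Borohydride 1,2-reduction of an enal, chemoselective because the aryl methyl ester is inert to NaBH4 at 0 °C; no stereocentre is formed.

**Step 3**
Reactants: 5 methyl 3-(hydroxymethyl)-2H-chromene-6-carboxylate
Product: 6 methyl 1a-(hydroxymethyl)-1,1a,2,7b-tetrahydrocyclopropa[c]chromene-6-carboxylate (racemic, cis-fused)
Conditions: Et2Zn, CH2I2, CH2Cl2, 0 °C → rt
Reagents that add atoms: diiodomethane, ICI
Why: Hydroxyl-directed Simmons–Smith cyclopropanation (Furukawa variant), in which the zinc alkoxide of 5 delivers CH2 by concerted syn addition to the adjacent trisubstituted C3=C4 bond, so C1a and C7b are set together as the only possible cis fusion, in racemic form because nothing chiral is present.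

**Step 4**
Reactants: 6 methyl 1a-(hydroxymethyl)-1,1a,2,7b-tetrahydrocyclopropa[c]chromene-6-carboxylate
Product: 9 methyl 3-methylidene-2,3-dihydro-1-benzoxepine-7-carboxylate, via cyclopropylcarbinyl mesylate 7 (not isolated), via benzoxepin-5-yl cation 8 (not isolated)
Conditions: Ms2O, i-Pr2NEt, CH2Cl2 (dilute), −20 °C → 40 °C
Reagents that add atoms: none
Why: O-Mesylation gives 7, whose primary C–O bond ionises with σ-participation of the cyclopropane, and of the two ring bonds flanking C1a the fusion bond C1a–C7b breaks, because this places the charge on C7b (secondary, benzylic, ortho to the ring oxygen) whereas cleavage of C1a–C1 would give a primary cation. This turns the CH2OMs carbon into the exocyclic methylene, moves the former carbenoid CH2 into the ring as C4 and enlarges the six-membered pyran to the seven-membered cation 8, from which the amine removes a proton at C4, the only hydrogen-bearing neighbour of C5, so C4=C5 forms without regiochemical choice. The closest known reaction type is the cyclopropylcarbinyl-to-homoallyl cation rearrangement (Julia-type opening of cyclopropyl carbinols), as used for one-carbon enlargement of bicyclo[n.1.0]alkan-1-ylmethanols and for dehydrative opening of 2-arylcyclopropylmethanols to 1-aryl-1,3-dienes. No ring is closed, since the seven-membered ring arises by scission of the zero-atom bridge of the 3-oxabicyclo[4.1.0]heptane unit, so no closure mode applies. No stereocentre is formed, the two of 6 are erased, and the new ring alkene can only be cis. The step needs endocyclic rather than exocyclic bond cleavage or cyclobutyl capture, secured by the aryl donor on C7b and the reversibility of the less stabilised cations, and it needs the diene to survive, secured by excess hindered base, dilution and the C7 ester, which lowers the nucleophilicity of the styrene unit.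

**Step 5**
Reactants: 9 methyl 3-methylidene-2,3-dihydro-1-benzoxepine-7-carboxylate
Product: 10 (3-methylidene-2,3-dihydro-1-benzoxepin-7-yl)methanol
Conditions: LiAlH4, THF, 0 °C
Reagents that add atoms: none
Why: Hydride reduction of an aryl ester to the benzylic alcohol; the unactivated diene and the allyl aryl ether are inert to LiAlH4 at 0 °C.

**Step 6**
Reactants: 10 (3-methylidene-2,3-dihydro-1-benzoxepin-7-yl)methanol; 11 stearoyl chloride
Product: 12 (3-methylidene-2,3-dihydro-1-benzoxepin-7-yl)methyl octadecanoate (target)
Conditions: Et3N, DMAP (cat.), CH2Cl2, 0 °C → rt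
Reagents that add atoms: none
Why: DMAP-catalysed acylation of a primary benzylic alcohol with an acid chloride, with the amine keeping the medium basic so that the p-alkoxybenzyl position and the diene are not exposed to acid.

**Compound list**
1 | methyl 3-formyl-4-hydroxybenzoate | COC(=O)c1ccc(O)c(C=O)c1 | starting material
2 | acrolein | C=CC=O | starting material
3 | methyl 3-formyl-4-(3-oxopropoxy)benzoate | COC(=O)c1ccc(OCCC=O)c(C=O)c1 | intermediate
4 | methyl 3-formyl-2H-chromene-6-carboxylate | COC(=O)c1ccc2OCC(C=O)=Cc2c1 | intermediate
5 | methyl 3-(hydroxymethyl)-2H-chromene-6-carboxylate | COC(=O)c1ccc2OCC(CO)=Cc2c1 | intermediate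
6 | methyl 1a-(hydroxymethyl)-1,1a,2,7b-tetrahydrocyclopropa[c]chromene-6-carboxylate (racemic, cis-fused, one enantiomer drawn) | OC[C@]12C[C@H]1c1cc(C(=O)OC)ccc1OC2 | intermediate
7 | methyl 1a-[(methylsulfonyloxy)methyl]-1,1a,2,7b-tetrahydrocyclopropa[c]chromene-6-carboxylate (racemic, cis-fused, one enantiomer drawn) | CS(=O)(=O)OC[C@]12C[C@H]1c1cc(C(=O)OC)ccc1OC2 | intermediate
8 | 7-(methoxycarbonyl)-3-methylidene-2,3,4,5-tetrahydro-1-benzoxepin-5-ylium | C=C1C[CH+]c2cc(C(=O)OC)ccc2OC1 | intermediate
9 | methyl 3-methylidene-2,3-dihydro-1-benzoxepine-7-carboxylate | C=C1C=Cc2cc(C(=O)OC)ccc2OC1 | intermediate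
10 | (3-methylidene-2,3-dihydro-1-benzoxepin-7-yl)methanol | C=C1C=Cc2cc(CO)ccc2OC1 | intermediate
11 | stearoyl chloride (octadecanoyl chloride) | ClC(=O)CCCCCCCCCCCCCCCCC | starting material
12 | (3-methylidene-2,3-dihydro-1-benzoxepin-7-yl)methyl octadecanoate | C=C1C=Cc2cc(COC(=O)CCCCCCCCCCCCCCCCC)ccc2OC1 | target

Total step count: 6. Longest linear sequence: 6.

**Steps most likely to fail**

Step 4. The delocalised cation may be captured by returning mesylate before the fusion bond has broken, at the cyclopropylcarbinyl or cyclobutyl stage. The diene may also be consumed by cationic oligomerisation as it forms.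
- The fallback sets out from 1 and comes back at 9. It inserts the ring carbon as a dihalocarbene, an edit known on 2H-chromenes.
- An amine-catalysed Petasis-type chromene synthesis of 1 with isopropenylboronic acid (Bn2NH, dioxane, 90 °C) should give methyl 3-methyl-2H-chromene-6-carboxylate F1.
- Dibromocarbene addition (CHBr3, KOt-Bu, hexane, 0 °C) should give methyl 1,1-dibromo-1a-methyl-1,1a,2,7b-tetrahydrocyclopropa[c]chromene-6-carboxylate F2.
- Heating with 2,6-lutidine in toluene should trigger the disrotatory electrocyclic opening with departure of the endo bromide. Loss of a proton from the methyl group should then lead to methyl 4-bromo-3-methylidene-2,3-dihydro-1-benzoxepine-7-carboxylate F3.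
- Pd-catalysed formate hydrodebromination (Pd(PPh3)4, HCO2H, Et3N, DMF) should remove the helper bromine and give 9.

Step 3. Methylene transfer to the trisubstituted, ester-deactivated styrene-type alkene may be sluggish. O-methylation of the zinc alkoxide or Lewis-acid opening of the product by zinc iodide could then compete.
- The fallback sets out from 4 and comes back at 6, with the polarity of the methylene transfer inverted.
- A Corey–Chaykovsky cyclopropanation of enal 4 (Me3S(O)I, NaH, DMSO, rt; Michael-initiated ring closure) should give methyl 1a-formyl-1,1a,2,7b-tetrahydrocyclopropa[c]chromene-6-carboxylate F4.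
- NaBH4 in MeOH at 0 °C should then reduce F4 to 6.

Step 1. Acrolein may polymerise, and the oxa-Michael addition of the weakly nucleophilic, ester-deactivated phenoxide is reversible, so conversion may stall.
- The fallback sets out from 1 and comes back at 3, which closes to 4. The O–C2 bond is made by alkylation instead of conjugate addition.
- Reaction of 1 with 2-(2-bromoethyl)-1,3-dioxolane (K2CO3, DMF, 70 °C) should give methyl 4-[2-(1,3-dioxolan-2-yl)ethoxy]-3-formylbenzoate F5.
- Acetal hydrolysis (aq. HCl, THF) releases 3, and pyrrolidinium acetate should bring about its aldol condensation to 4.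

**Further compounds**
F1 | step 4 | methyl 3-methyl-2H-chromene-6-carboxylate | COC(=O)c1ccc2OCC(C)=Cc2c1
F2 | step 4 | methyl 1,1-dibromo-1a-methyl-1,1a,2,7b-tetrahydrocyclopropa[c]chromene-6-carboxylate (racemic, cis-fused, one enantiomer drawn) | C[C@]12C(Br)(Br)[C@H]1c1cc(C(=O)OC)ccc1OC2
F3 | step 4 | methyl 4-bromo-3-methylidene-2,3-dihydro-1-benzoxepine-7-carboxylate | C=C1C(Br)=Cc2cc(C(=O)OC)ccc2OC1
F4 | step 3 | methyl 1a-formyl-1,1a,2,7b-tetrahydrocyclopropa[c]chromene-6-carboxylate (racemic, cis-fused, one enantiomer drawn) | O=C[C@]12C[C@H]1c1cc(C(=O)OC)ccc1OC2
F5 | step 1 | methyl 4-[2-(1,3-dioxolan-2-yl)ethoxy]-3-formylbenzoate | COC(=O)c1ccc(OCCC2OCCO2)c(C=O)c1
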